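At 50 h, and earlier at 5.0 h, you read the flasks below, with the earlier runs to go on.

| flask | substrate | coupling partner | capture agent | free catalyst | remark | time |
|---|---|---|---|---|---|---|
| Sunday's | 0.36 M | 0.54 M | 0.018 M | 73 mM | run made earlier |  |
| Tuesday's | 0.36 M | 0.54 M | 0.018 M | 200 mM | run made earlier |  |
| Saturday's | 0.80 M | 0.54 M | 0.018 M | 54 mM | run made earlier |  |
| winter | 1.5 M | 0.540 M | 0.0500 M | 54 mM |  | 50 h |
| noon | 0.36 M | 0.200 M | 0.0500 M | 54 mM |  | 50 h |
| autumn | 0.25 M | 0.540 M | 0.0400 M | 54 mM |  | 50 h |
| dawn | 1.5 M | 0.540 M | 0.0180 M | 150 mM |  | 50 h |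
| dusk | 0.36 M | 0.540 M | 0.0180 M | 54 mM |  | 50 h |

| run | time / h | product / % | substrate / % |
|---|---|---|---|
| Sunday's | 3.00 | 14 | 79 |
| Sunday's | 6.00 | 29 | 65 |
| Sunday's | 15.0 | 54 | 36 |
| Sunday's | 40.0 | 86 | 5 |
| Tuesday's | 8.00 | 60 | 22 |
| Tuesday's | 20.0 | 78 | 3 |
| Tuesday's | 25.0 | 78 | 1 |
| Tuesday's | 40.0 | 81 | 1 |
| Saturday's | 4.00 | 5 | 90 |
| Saturday's | 12.0 | 20 | 77 |
| Saturday's | 25.0 | 33 | 64 |
| Saturday's | 40.0 | 40 | 54 |

(scatter of a reading: 1.5 percentage points)

- ranking by amount of product, in percent of the substrate charged, from high to low, at 50 h (winter / noon / autumn / dawn / dusk)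
- the same order at 5.0 h (winter / noon / autumn / dawn / dusk)
- the amount of product, in percent of the substrate charged of the flask you put first, at 50 h
- the amount of product, in percent of the substrate charged of the flask you put last, at 50 h

- the earlier runs were read with a standard deviation of 1.5 percentage points
- no earlier run changes the charge of capture agent; that part of a forecast is a guess

Count half-lives. In Sunday's run the substrate stood at 36% after 15.0 h, which is a half-life of 10.2 h. Tuesday's run gives 3.66 h. Scaled to 54 mM of free catalyst, these become 13.8 h and 13.6 h, so the clock runs with the catalyst. Time over half-life gives 3.63 for dusk, and this is the half-life count. On that count I expect 8.05% of dusk's substrate to remain at 50 h.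

Saturday's run is different. With 0.80 M of substrate charged, it still held 54% of it at 40.0 h, later than dusk's half-life. It lost substrate at 15.3 mM h⁻¹ on average over its first 12.0 h, while dusk's clock starts at 18.1 mM h⁻¹. So I expect autumn, with a smaller charge of substrate than dusk, to count more half-lives.

Now I bracket autumn. Sunday's last reading leaves some substrate unaccounted for, which scales to 24.0 mM at 54 mM of free catalyst. I subtract that and guess that the capture agent changes nothing. From above, with all substrate used, autumn gives 90.4%. From below, on dusk's clock, it gives 82.4%. To tighten this, let the half-life shrink with the charge: autumn then counts 5.23 and gives 87.8%. The same reckoning gives dusk 85.3%, so I put autumn first, ahead of dusk. Coupling partner is the limiting reagent in winter and dawn, below the substrate, and in noon. If each product takes one coupling partner, winter and dawn stay under 36.0% and noon under 55.6%.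

The forecast says dusk > autumn > noon > dawn > winter at 50 h and dusk > autumn > dawn > noon > winter at 5.0 h, with 83% on top and 20% at the bottom. It gives autumn 79, “with a larger relative gap”. That stands outside my bracket, which starts at 82.4%.

The flasks give autumn > dusk > noon > dawn > winter and autumn > dusk > dawn > noon > winter, with 89.8% on top and 24.9% at the bottom.

    catalyst intermediate B + capture agent → trapped intermediate (k = 8.30 × 10⁻⁵ M⁻¹ s⁻¹)
    substrate + catalyst intermediate A → catalyst intermediate B (k = 0.00570 M⁻¹ s⁻¹)
    coupling partner + free catalyst ⇌ catalyst intermediate A (K = 0.640 M⁻¹, k = 2.90 × 10⁻⁴ M⁻¹ s⁻¹)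
    catalyst intermediate B ⇌ free catalyst + product (K = 0.430 M, k = 4.70 × 10⁻⁴ s⁻¹)

In autumn, half of the release of product from catalyst intermediate B up to 50.0 h was done by 10.1 h, and 86% of the making of catalyst intermediate A from coupling partner and free catalyst up to that time was done by 25.0 h. At 50.0 h, autumn held 1.36% of its substrate, the equivalent of 6.20 half-lives against the 5.23 I counted, while dusk held 8.28% where its count gave 8.05%. My count for the neighbour of autumn with 0.22 M of free catalyst is 21.3 half-lives, and at 50.0 h that flask holds 0% of its substrate and 70.7% product.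

The readings were computed for an exercise.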